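Target plus starting material stays constant in these runs: Thursday's run sums to 100% at 3.00 d and Tuesday's to 99.7% at 3.00 d, so I follow the target. Thursday's run has the flask's charges of starting material, second substrate and partner, but its c(free catalyst) is 4 mM against 2.0 mM.

| setting | Tuesday's | Monday's | Thursday's | flask |
|---|---|---|---|---|
| starting material | 1 M | 1 M | 1 M | 1.0 M |
| second substrate | 0.50 M | 0.75 M | 1 M | 1.00 M |
| partner | 1.05 M | 1.05 M | 1.05 M | 1.05 M |
| free catalyst | 2 mM (in portions, 2) | 2 mM (in portions, 2) | 4 mM (in portions, 2) | 2.0 mM (in portions, 2) |
| remark | run made earlier; portions every 5.0 h | run made earlier; portions every 5.0 h | run made earlier; portions every 5.0 h | the portions of free catalyst follow each other after 5.0 h, the first at the start |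
| time |  |  |  | 5.0 d |

| run | time / d | target / % | starting material / % |
|---|---|---|---|
| Tuesday's | 0.250 | 2.4 | 97.4 |
| Tuesday's | 0.417 | 5.0 | 95.8 |
| Tuesday's | 0.625 | 8.6 | 91.4 |
| Tuesday's | 1.04 | 13.9 | 87.0 |
| Tuesday's | 1.67 | 20.0 | 80.1 |
| Tuesday's | 3.00 | 29.6 | 70.1 |
| Monday's | 0.208 | 1.1 | 98.6 |
| Monday's | 0.625 | 7.8 | 92.2 |
| Monday's | 1.04 | 11.8 | 87.9 |
| Monday's | 1.67 | 17.5 | 82.0 |
| Monday's | 2.50 | 23.0 | 76.3 |
| Monday's | 3.00 | 26.0 | 73.9 |
| Thursday's | 0.250 | 3.5 | 96.0 |
| Thursday's | 0.833 | 16.2 | 83.8 |
| Thursday's | 1.25 | 21.9 | 77.7 |
| Thursday's | 2.00 | 29.0 | 70.8 |
| Thursday's | 3.00 | 33.8 | 66.2 |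

(each reading ± 0.3 percentage points)

- the analysis behind the earlier runs scatters by 0.3 percentage points, standard deviation
- the reaction counts as stopped when no species that holds the starting material changes by six tenths of a point or more over the second half of the time

- the state of affairs at 5.0 d: stopped, and by what, or still going (it is still moving / all of the starting material has reacted / the partner has run out first / forward and back rates have come level / no working catalyst is left)
- the target standing at 5.0 d, as a percentage of the starting material charged

I reckon up a ladder of times. On the shortest rung, the second portion goes in at 5.0 h, far inside the 5.0 d asked, so I treat the flask as holding its whole catalyst charge after that. On the next rung, Thursday's run fades: it gains 13 percentage points in 0.583 d early and 4.8 points in its last 1.00 d, a slower pace.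

The top rung is the flask at 5.0 d, which corresponds to 2.50 d on Thursday's run. I call this the matched time, Thursday's clock time with the same catalyst charge multiplied by time. A straight line between Thursday's two neighbouring readings gives 31.4% there.

As a check, I extend Tuesday's and Monday's readings at 3.00 d in a straight line to the flask's second substrate, which gives 22.4%. Thursday's run at the matched 1.50 d reads 24.3%. The 1.9 points lag takes my figure down to 29.5%. The second half of the flask matches Thursday's run from 1.25 d to 2.50 d, where that run gains 9.5 points, which clears the margin for stopped in the conditions above, so I say it is still moving.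

The forecast says it is still moving and 31.5%, above my figure: “The level is still rising, with several points gained over the second half”.

The flask gives it is still moving and 28.4%.

    starting material + free catalyst ⇌ catalyst intermediate A (K = 1.00 /M, k = 21.0 /M/h)
    partner + catalyst intermediate A → free catalyst + target (k = 12.0 /M/h)
    second substrate + free catalyst ⇌ catalyst intermediate B (K = 1.30 /M, k = 52.0 /M/h)
    partner + catalyst intermediate B → free catalyst + second product (k = 10.0 /M/h)
    partner → decomposed reagent (k = 0.00660 /h)

The flask stands 3 points below the straight-line reading at the matched 2.50 d, and its target gains 7.3 points over the second half. A neighbouring flask with 0.0080 M of free catalyst has a matched time of 10.0 d, beyond Thursday's last reading at 3.00 d, so no reading serves it. That neighbour reaches 42.5% of target, and its partner, the limiting reagent there, is down to 0.14% of its charge.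

(Readings and results come from a simulation on assumed constants.)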